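Ring C of the (2S)-flavanone is opened at the aryl ether bond O1–C8a and the aryl ketone bond C4–C4a. Ring A then becomes a 3,5-bis(allyloxy)-4-prenyl aryne and the remainder an (S)-3-aryl-3-silyloxypropanoate that already carries C2 and the (R)-epoxide. One fluoride-triggered operation frees the alkoxide, adds it to the aryne at C8a and lets the C4a carbanion acylate on the ester, closing the pyranone with C2 untouched. The step exploits the ortho relationship of C8a and C4a in ring A and the C5 oxygen beside C4a, which polarises the aryne and fixes the regiochemistry. Allyl ethers, stable to fluoride, are removed last with palladium under near-neutral conditions that spare the epoxide.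

Key step: step 13

Remark: the sense of induction of the (S,S)-TsDPEN ruthenium catalyst (aryl ketone to (S)-carbinol) and of the D-fructose-derived Shi ketone (2-methylalk-2-ene to (R)-epoxide) is assumed to follow their behaviour with simple aryl ketones and trisubstituted olefins.

Step 1
Reactants: 1 phloroglucinol; 2 prenyl bromide
Product: 3 2-prenylphloroglucinol
Conditions: DBU, THF, 0 °C to rt (1 in excess)
Reagents that add atoms: none
Why: C-alkylation of the ambident phloroglucinol anion at one of its three equivalent ring carbons by the allylic bromide, with the excess of 1 limiting polyprenylation.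

Step 2
Reactants: 3 2-prenylphloroglucinol
Product: 4 2-prenyl-5-(triisopropylsilyloxy)benzene-1,3-diol
Conditions: TIPSCl (1.0 equiv), imidazole, DMF, −20 to 0 °C
Reagents that add atoms: triisopropylsilyl chloride, CC(C)[Si](Cl)(C(C)C)C(C)C
Why: Sterically controlled silylation, in which the hydroxyl para to the prenyl group has no ortho substituent and should react first with the bulky silyl chloride.

Step 3
Reactants: 4 2-prenyl-5-(triisopropylsilyloxy)benzene-1,3-diol
Product: 5 [3,5-bis(allyloxy)-4-prenylphenoxy]triisopropylsilane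
Conditions: allyl bromide, K2CO3, acetone, reflux
Reagents that add atoms: allyl bromide, C=CCBr
Why: Williamson etherification of the two remaining phenols, which the aryl triisopropylsilyl ether should survive in acetone.

Step 4
Reactants: 5 [3,5-bis(allyloxy)-4-prenylphenoxy]triisopropylsilane
Product: 6 3,5-bis(allyloxy)-4-prenylphenol
Conditions: TBAF, AcOH, THF, 0 °C
Reagents that add atoms: none
Why: Fluoride cleavage of the aryl silyl ether, buffered with acetic acid so that no free phenoxide is exposed.

Step 5
Reactants: 6 3,5-bis(allyloxy)-4-prenylphenol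
Product: 7 2-bromo-3,5-bis(allyloxy)-4-prenylphenol
Conditions: NBS (1.0 equiv), CH2Cl2, −78 °C
Reagents that add atoms: N-bromosuccinimide, O=C1CCC(=O)N1Br
Why: Electrophilic aromatic bromination of a phloroglucinol-type phenol should be much faster than attack on the alkenes, and the two free ring positions are equivalent so only the stoichiometry has to be controlled.

Step 6
Reactants: 7 2-bromo-3,5-bis(allyloxy)-4-prenylphenol
Product: 11 3,5-bis(allyloxy)-4-prenyl-2-(trimethylsilyl)phenyl trifluoromethanesulfonate, via aryl trimethylsilyl ether 8 (not isolated), via aryllithium 9 (not isolated), via lithium phenoxide 10 (not isolated)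
Conditions: HMDS, THF, 65 °C, evaporate; n-BuLi, THF, −78 °C; Tf2O, −78 to 0 °C
Reagents that add atoms: hexamethyldisilazane, C[Si](C)(C)N[Si](C)(C)C; trifluoromethanesulfonic anhydride, O=S(=O)(OS(=O)(=O)C(F)(F)F)C(F)(F)F
Why: O-silylation, bromine–lithium exchange, 1,3 O-to-C silyl shift (retro-Brook rearrangement) and O-triflation form the standard route to ortho-silylaryl triflates, and at −78 °C the silyl shift should outrun carbolithiation of the neighbouring allyl ether.

Step 7
Reactants: 12 4'-hydroxyacetophenone; 2 prenyl bromide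
Product: 13 4'-hydroxy-3'-prenylacetophenone
Conditions: KOH, H2O, 0 °C to rt
Reagents that add atoms: none
Why: ortho-C-alkylation of a phenoxide by prenyl bromide in water, where hydrogen bonding to the phenoxide oxygen favours C- over O-alkylation, with O-prenyl and diprenyl by-products removed by chromatography.

Step 8
Reactants: 13 4'-hydroxy-3'-prenylacetophenone
Product: 14 4'-(allyloxy)-3'-prenylacetophenone
Conditions: allyl bromide, K2CO3, acetone, reflux
Reagents that add atoms: allyl bromide, C=CCBr
Why: Williamson etherification of the phenol.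

Step 9
Reactants: 14 4'-(allyloxy)-3'-prenylacetophenone; 15 dimethyl carbonate
Product: 16 methyl 3-[4-(allyloxy)-3-prenylphenyl]-3-oxopropanoate
Conditions: NaH, THF, reflux; then AcOH
Reagents that add atoms: none
Why: Crossed Claisen condensation of the methyl ketone enolate with dimethyl carbonate, driven by deprotonation of the β-keto ester formed.

Step 10
Reactants: 16 methyl 3-[4-(allyloxy)-3-prenylphenyl]-3-oxopropanoate
Product: 17 methyl (3S)-3-[4-(allyloxy)-3-prenylphenyl]-3-hydroxypropanoate
Conditions: RuCl(p-cymene)[(S,S)-TsDPEN] (1 mol %), HCO2H/Et3N (5:2), 30 °C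
Reagents that add atoms: none
Why: Noyori asymmetric transfer hydrogenation, in which the (S,S)-catalyst delivers hydride to the aryl ketone face that gives the (S)-carbinol and the outer-sphere mechanism leaves both alkenes alone.

Step 11
Reactants: 17 methyl (3S)-3-[4-(allyloxy)-3-prenylphenyl]-3-hydroxypropanoate
Product: 18 methyl (3S)-3-[4-(allyloxy)-3-{[(2R)-3,3-dimethyloxiran-2-yl]methyl}phenyl]-3-hydroxypropanoate
Conditions: Shi ketone derived from D-fructose (30 mol %), KHSO5 (as Oxone, 2KHSO5·KHSO4·K2SO4), K2CO3, Bu4NHSO4, MeCN/dimethoxymethane, aqueous Na2B4O7/Na2EDTA buffer, 0 °C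
Reagents that add atoms: potassium peroxymonosulfate KHSO5, [K+].[O-]S(=O)(=O)OO
Why: Shi epoxidation, in which the chiral dioxirane attacks the electron-rich trisubstituted prenyl alkene in preference to the terminal allyl ether alkene and its spiro transition state sets the (R) epoxide carbon under reagent control.

Step 12
Reactants: 18 methyl (3S)-3-[4-(allyloxy)-3-{[(2R)-3,3-dimethyloxiran-2-yl]methyl}phenyl]-3-hydroxypropanoate
Product: 19 methyl (3S)-3-[4-(allyloxy)-3-{[(2R)-3,3-dimethyloxiran-2-yl]methyl}phenyl]-3-(trimethylsilyloxy)propanoate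
Conditions: N-(trimethylsilyl)imidazole, CH2Cl2, rt
Reagents that add atoms: N-(trimethylsilyl)imidazole, C[Si](C)(C)n1ccnc1
Why: Neutral O-silylation that releases only imidazole and spares the epoxide, giving the latent proton-free alkoxide for the next step.

Step 13
Reactants: 19 methyl (3S)-3-[4-(allyloxy)-3-{[(2R)-3,3-dimethyloxiran-2-yl]methyl}phenyl]-3-(trimethylsilyloxy)propanoate; 11 3,5-bis(allyloxy)-4-prenyl-2-(trimethylsilyl)phenyl trifluoromethanesulfonate
Product: 23 (2S)-5,7-bis(allyloxy)-2-[4-(allyloxy)-3-{[(2R)-3,3-dimethyloxiran-2-yl]methyl}phenyl]-6-prenylchroman-4-one, via aryne 20 (not isolated), via cesium alkoxide 21 (not isolated), via aryl cesium adduct 22 (not isolated)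
Conditions: CsF, 18-crown-6, THF, 0 °C to rt (11 in excess, added slowly)
Reagents that add atoms: none
Why: Proposed new method: fluoride removes the O-silyl group of 19 to give the proton-free alkoxide 21 and converts 11 into aryne 20; 21 adds to the aryne carbon remote from the flanking allyloxy group (future C8a), and the aryl anion 22 at the carbon next to that allyloxy group (future C4a) attacks the methyl ester in an intramolecular addition–elimination that expels methoxide, which excess 11 should consume while releasing more aryne. The closest known reaction type is the fluoride-mediated annulation of arynes with methyl salicylates to xanthones, together with aryne insertion into the C–O bond of carboxylic acids and the ring expansion of β-lactams by arynes; here an aliphatic β-hydroxy ester, freed as its alkoxide, replaces the phenolic partner. Ring C is closed by a formal [4+2] annulation whose ring-closing event is a 6-exo-trig acyl substitution by the aryl anion. No stereocentre is created: C2 is the carbinol carbon of 19 and keeps its (S) configuration because its C–O bond is never broken, and the epoxide is not touched. The step needs regioselective addition to the unsymmetrical aryne, secured by the C5 allyloxy group whose inductive polarisation makes the distal aryne carbon the electrophile, and cyclisation faster than protonation of 22, secured by the aprotic medium and the silyl ether as alkoxide source.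

Step 14
Reactants: 23 (2S)-5,7-bis(allyloxy)-2-[4-(allyloxy)-3-{[(2R)-3,3-dimethyloxiran-2-yl]methyl}phenyl]-6-prenylchroman-4-one
Product: 24 (2S)-2-[3-{[(2R)-3,3-dimethyloxiran-2-yl]methyl}-4-hydroxyphenyl]-5,7-dihydroxy-6-prenylchroman-4-one
Conditions: Pd(PPh3)4 (10 mol %), N-methylaniline, THF, rt, dark
Reagents that add atoms: none
Why: Tsuji–Trost deallylation, in which zerovalent palladium ionises the three aryl allyl ethers and the weakly basic amine captures the allyl fragments, conditions under which the epoxide, the prenyl group and the base-labile C2 centre should survive.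

Compound list
1 | phloroglucinol (benzene-1,3,5-triol) | Oc1cc(O)cc(O)c1 | starting material
2 | prenyl bromide (1-bromo-3-methylbut-2-ene) | CC(C)=CCBr | starting material
3 | 2-prenylphloroglucinol | CC(C)=CCc1c(O)cc(O)cc1O | intermediate
4 | 2-prenyl-5-(triisopropylsilyloxy)benzene-1,3-diol | CC(C)=CCc1c(O)cc(O[Si](C(C)C)(C(C)C)C(C)C)cc1O | intermediate
5 | [3,5-bis(allyloxy)-4-prenylphenoxy]triisopropylsilane | CC(C)=CCc1c(OCC=C)cc(O[Si](C(C)C)(C(C)C)C(C)C)cc1OCC=C | intermediate
6 | 3,5-bis(allyloxy)-4-prenylphenol | CC(C)=CCc1c(OCC=C)cc(O)cc1OCC=C | intermediate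
7 | 2-bromo-3,5-bis(allyloxy)-4-prenylphenol | CC(C)=CCc1c(OCC=C)cc(O)c(Br)c1OCC=C | intermediate
8 | [2-bromo-3,5-bis(allyloxy)-4-prenylphenoxy]trimethylsilane | CC(C)=CCc1c(OCC=C)cc(O[Si](C)(C)C)c(Br)c1OCC=C | intermediate
9 | [2,4-bis(allyloxy)-3-prenyl-6-(trimethylsilyloxy)phenyl]lithium | CC(C)=CCc1c(OCC=C)cc(O[Si](C)(C)C)c([Li])c1OCC=C | intermediate
10 | lithium 3,5-bis(allyloxy)-4-prenyl-2-(trimethylsilyl)phenoxide | CC(C)=CCc1c(OCC=C)cc([O-])c([Si](C)(C)C)c1OCC=C.[Li+] | intermediate
11 | 3,5-bis(allyloxy)-4-prenyl-2-(trimethylsilyl)phenyl trifluoromethanesulfonate | CC(C)=CCc1c(OCC=C)cc(OS(=O)(=O)C(F)(F)F)c([Si](C)(C)C)c1OCC=C | intermediate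
12 | 4'-hydroxyacetophenone | CC(=O)c1ccc(O)cc1 | starting material
13 | 4'-hydroxy-3'-prenylacetophenone | CC(=O)c1ccc(O)c(CC=C(C)C)c1 | intermediate
14 | 4'-(allyloxy)-3'-prenylacetophenone | CC(=O)c1ccc(OCC=C)c(CC=C(C)C)c1 | intermediate
15 | dimethyl carbonate | COC(=O)OC | starting material
16 | methyl 3-[4-(allyloxy)-3-prenylphenyl]-3-oxopropanoate | COC(=O)CC(=O)c1ccc(OCC=C)c(CC=C(C)C)c1 | intermediate
17 | methyl (3S)-3-[4-(allyloxy)-3-prenylphenyl]-3-hydroxypropanoate | COC(=O)C[C@@H](c1ccc(OCC=C)c(CC=C(C)C)c1)O | intermediate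
18 | methyl (3S)-3-[4-(allyloxy)-3-{[(2R)-3,3-dimethyloxiran-2-yl]methyl}phenyl]-3-hydroxypropanoate | COC(=O)C[C@@H](c1ccc(OCC=C)c(C[C@H]2OC2(C)C)c1)O | intermediate
19 | methyl (3S)-3-[4-(allyloxy)-3-{[(2R)-3,3-dimethyloxiran-2-yl]methyl}phenyl]-3-(trimethylsilyloxy)propanoate | COC(=O)C[C@@H](c1ccc(OCC=C)c(C[C@H]2OC2(C)C)c1)O[Si](C)(C)C | intermediate
20 | 3,5-bis(allyloxy)-4-prenylbenzyne | C1#CC(OCC=C)=C(CC=C(C)C)C(OCC=C)=C1 | intermediate
21 | cesium (1S)-1-[4-(allyloxy)-3-{[(2R)-3,3-dimethyloxiran-2-yl]methyl}phenyl]-3-methoxy-3-oxopropan-1-olate | COC(=O)C[C@@H](c1ccc(OCC=C)c(C[C@H]2OC2(C)C)c1)[O-].[Cs+] | intermediate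
22 | aryl cesium adduct of 21 and 20 (carbanion ortho to the new ether oxygen and to an allyloxy group) | COC(=O)C[C@@H](c1ccc(OCC=C)c(C[C@H]2OC2(C)C)c1)Oc1cc(OCC=C)c(CC=C(C)C)c(OCC=C)[c-]1.[Cs+] | intermediate
23 | (2S)-5,7-bis(allyloxy)-2-[4-(allyloxy)-3-{[(2R)-3,3-dimethyloxiran-2-yl]methyl}phenyl]-6-prenylchroman-4-one | CC(C)=CCc1c(OCC=C)cc2c(c1OCC=C)C(=O)C[C@@H](c1ccc(OCC=C)c(C[C@H]3OC3(C)C)c1)O2 | intermediate
24 | (2S)-2-[3-{[(2R)-3,3-dimethyloxiran-2-yl]methyl}-4-hydroxyphenyl]-5,7-dihydroxy-6-prenylchroman-4-one | CC(C)=CCc1c(O)cc2c(c1O)C(=O)C[C@@H](c1ccc(O)c(C[C@H]3OC3(C)C)c1)O2 | target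

Total step count: 14. Longest linear sequence: 8 steps (steps 1–6, 13, 14 from 1; equally steps 7–14 from 12).

Steps most likely to fail

Step 13. The aryl anion may be protonated before it acylates, which would leave an uncyclised aryl ether. The free alkoxide may undergo retro-aldol cleavage or β-elimination. The product may open and reclose through its chalcone under the basic medium, eroding C2. The fallback uses the known insertion of an aryne into the C–O bond of a carboxylic acid followed by oxa-Michael closure, which still forms both ring bonds in one operation but no longer controls C2. It sets out from 18: treatment with MsCl and Et3N gives the benzylic mesylate methyl (3S)-3-[4-(allyloxy)-3-{[(2R)-3,3-dimethyloxiran-2-yl]methyl}phenyl]-3-(methylsulfonyloxy)propanoate F1, which DBU should eliminate in the same flask to methyl (E)-3-[4-(allyloxy)-3-{[(2R)-3,3-dimethyloxiran-2-yl]methyl}phenyl]acrylate F2. LiOH in aqueous THF, with acidification kept at about pH 5, should give (E)-3-[4-(allyloxy)-3-{[(2R)-3,3-dimethyloxiran-2-yl]methyl}phenyl]acrylic acid F3. Heating F3 with 11 and CsF in THF in a sealed tube should add the carboxylate to aryne 20 at the same carbon as before and move the acyl group to the neighbouring carbanion, giving the 2'-hydroxychalcone (E)-1-[4,6-bis(allyloxy)-2-hydroxy-3-prenylphenyl]-3-[4-(allyloxy)-3-{[(2R)-3,3-dimethyloxiran-2-yl]methyl}phenyl]prop-2-en-1-one F4. F4 should cyclise in the basic medium to 23 together with its C2 epimer (2R)-5,7-bis(allyloxy)-2-[4-(allyloxy)-3-{[(2R)-3,3-dimethyloxiran-2-yl]methyl}phenyl]-6-prenylchroman-4-one F5. Preparative HPLC on a chiral stationary phase would separate the two, and the route is rejoined at 23.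

Step 14. The liberated 4'-phenol may attack the neighbouring epoxide, C2 may epimerise under the amine conditions, or the hindered C5 allyl ether may be removed incompletely. The fallback exchanges the protecting groups and unveils the phenols enzymatically at neutral pH. It sets out from 23: Pd(PPh3)4 and Bu3SnH in CH2Cl2 should give the tris(tributylstannyl) ether of the target F6, which Ac2O in the same flask should convert into the triacetate (2S)-5,7-diacetoxy-2-[4-acetoxy-3-{[(2R)-3,3-dimethyloxiran-2-yl]methyl}phenyl]-6-prenylchroman-4-one F7. Lipase-catalysed alcoholysis of F7 (immobilised Candida antarctica lipase B, n-butanol, tert-butyl methyl ether, 40 °C) should then release the three phenols without acid, base or metal, rejoining the route at 24.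

Step 2. Silylation may be unselective among the three phenolic hydroxyls, falling on a flanking hydroxyl or giving bis-silylation. The fallback installs the prenyl group by directed ortho-metalation after the oxygens are differentiated, and also bypasses step 1. It sets out from 1: MOMCl (2 equiv) and iPr2NEt should give 3,5-bis(methoxymethoxy)phenol F8, and TIPSCl with imidazole its silyl ether [3,5-bis(methoxymethoxy)phenoxy]triisopropylsilane F9. n-BuLi in THF at 0 °C should lithiate between the two methoxymethyl ethers to the aryllithium [2,6-bis(methoxymethoxy)-4-(triisopropylsilyloxy)phenyl]lithium F10, which CuI and prenyl bromide 2 should convert into [3,5-bis(methoxymethoxy)-4-prenylphenoxy]triisopropylsilane F11. Brief treatment with HCl in MeOH at rt should remove both methoxymethyl groups and rejoin the route at 4.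

Further compounds
F1 | step 13 | methyl (3S)-3-[4-(allyloxy)-3-{[(2R)-3,3-dimethyloxiran-2-yl]methyl}phenyl]-3-(methylsulfonyloxy)propanoate | COC(=O)C[C@@H](c1ccc(OCC=C)c(C[C@H]2OC2(C)C)c1)OS(C)(=O)=O
F2 | step 13 | methyl (E)-3-[4-(allyloxy)-3-{[(2R)-3,3-dimethyloxiran-2-yl]methyl}phenyl]acrylate | COC(=O)/C=C/c1ccc(OCC=C)c(C[C@H]2OC2(C)C)c1
F3 | step 13 | (E)-3-[4-(allyloxy)-3-{[(2R)-3,3-dimethyloxiran-2-yl]methyl}phenyl]acrylic acid | OC(=O)/C=C/c1ccc(OCC=C)c(C[C@H]2OC2(C)C)c1
F4 | step 13 | (E)-1-[4,6-bis(allyloxy)-2-hydroxy-3-prenylphenyl]-3-[4-(allyloxy)-3-{[(2R)-3,3-dimethyloxiran-2-yl]methyl}phenyl]prop-2-en-1-one | O=C(/C=C/c1ccc(OCC=C)c(C[C@H]2OC2(C)C)c1)c1c(O)cc(OCC=C)c(CC=C(C)C)c1OCC=C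
F5 | step 13 | (2R)-5,7-bis(allyloxy)-2-[4-(allyloxy)-3-{[(2R)-3,3-dimethyloxiran-2-yl]methyl}phenyl]-6-prenylchroman-4-one | CC(C)=CCc1c(OCC=C)cc2c(c1OCC=C)C(=O)C[C@H](c1ccc(OCC=C)c(C[C@H]3OC3(C)C)c1)O2
F6 | step 14 | tris(tributylstannyl) ether of the target | CC(C)=CCc1c(O[Sn](CCCC)(CCCC)CCCC)cc2c(c1O[Sn](CCCC)(CCCC)CCCC)C(=O)C[C@@H](c1ccc(O[Sn](CCCC)(CCCC)CCCC)c(C[C@H]3OC3(C)C)c1)O2
F7 | step 14 | (2S)-5,7-diacetoxy-2-[4-acetoxy-3-{[(2R)-3,3-dimethyloxiran-2-yl]methyl}phenyl]-6-prenylchroman-4-one | CC(C)=CCc1c(OC(C)=O)cc2c(c1OC(C)=O)C(=O)C[C@@H](c1ccc(OC(C)=O)c(C[C@H]3OC3(C)C)c1)O2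
F8 | step 2 | 3,5-bis(methoxymethoxy)phenol | COCOc1cc(O)cc(OCOC)c1
F9 | step 2 | [3,5-bis(methoxymethoxy)phenoxy]triisopropylsilane | COCOc1cc(OCOC)cc(O[Si](C(C)C)(C(C)C)C(C)C)c1
F10 | step 2 | [2,6-bis(methoxymethoxy)-4-(triisopropylsilyloxy)phenyl]lithium | COCOc1cc(O[Si](C(C)C)(C(C)C)C(C)C)cc(OCOC)c1[Li]
F11 | step 2 | [3,5-bis(methoxymethoxy)-4-prenylphenoxy]triisopropylsilane | COCOc1cc(O[Si](C(C)C)(C(C)C)C(C)C)cc(OCOC)c1CC=C(C)C
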